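**Plan**

- Numbering: ring C1 (O-angelate), C2, C3 (CH3), C4 (OH), C5, C6; chain C7 (CH3), C8, C9 (OAc), C10=C11. In the chair of the cyclohexane ring that holds the C6 chain equatorial, C1–O and C3–CH3 are also equatorial and only C4–OH is axial. The ring can therefore be closed reversibly around a fixed C3 if C4 is carried as a nitro (later carbonyl) carbon.
- Retrosynthesis: cut the C1–O(angeloyl) and C9–O(acetyl) ester bonds, then C9–C10 (isobutenyl anion onto a C9 lactone carbonyl), then C7=C8 (olefination inside a C1–O–C9 tether), then C1–C6 and C4–C5 together (aldol and Michael), and last C3–C4 (nitromethane onto crotonaldehyde).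
- Forward: C3–C4 is made first; the carbocycle, the only ring of the target, arises in step 2 from the nitro aldehyde and methyl vinyl ketone. A temporary trans-fused δ-lactone ring is closed at C7=C8, used to set C7, and opened by the isobutenyl nucleophile; the two esters follow.
- Stereochemistry: C3 from an amine catalyst; C1 and C6 by equilibration to the all-equatorial ketol; C4 by equatorial hydride attack on the ketone unmasked from the nitro group; C7 by axial hydride delivery to the trans-fused unsaturated lactone; C9 by oxazaborolidine-controlled reduction; the Z ester geometry comes with angelic acid.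

Key step: step 2

Remark: C4 of compounds 5 to 9 is drawn with the nitro group equatorial; its epimer is equally usable because C4 becomes trigonal in step 5.

**Route**

Step 1
Reactants: 1 (E)-crotonaldehyde; 2 nitromethane
Product: 3 (3S)-3-methyl-4-nitrobutanal
Conditions: (R)-2-[diphenyl(trimethylsilyloxy)methyl]pyrrolidine (10 mol %), PhCO2H (20 mol %), 2 (3 equiv), MeOH, rt
Reagents that add atoms: none
Why: Iminium-catalysed enantioselective Michael addition of a nitroalkane to an enal (diarylprolinol silyl ether catalysis), in which the diphenyl(silyloxy)methyl group of the (R)-catalyst blocks one face of the E-iminium ion so that nitromethane should add to the other face of C3, which for a methyl substituent corresponds to the (S)-aldehyde.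

Step 2
Reactants: 3 (3S)-3-methyl-4-nitrobutanal; 4 methyl vinyl ketone
Product: 6 (1R,2R,4S,5S)-2-acetyl-5-methyl-4-nitrocyclohexan-1-ol, via Michael adduct (3S)-3-methyl-4-nitro-7-oxooctanal 5 (not isolated)
Conditions: 4 (1.1 equiv, slow addition), DBU (0.2 equiv), THF, −20 °C to 0 °C; AcOH quench
Reagents that add atoms: none
Why: Base-mediated domino nitro-Michael addition and intramolecular aldol addition (the ketol-forming half of a Robinson-type annulation): the C4 nitronate of 3 adds to the terminal carbon of 4 to form C4–C5, and the methyl ketone of 5 then enolises toward C6 and adds to the C1 aldehyde to form C1–C6. The carbocycle closes in a 6-(enolexo)-exo-trig mode; closure from the methyl side would need an eight-membered ring, and the other six-ring aldol (aldehyde enolate onto the ketone) gives a less stable tertiary ketol that should revert. C1 and C6 are set under thermodynamic control, because retro-aldol/aldol exchange and enolisation at C6 are reversible with DBU, so the material should collect in the chair in which hydroxyl, acetyl and the fixed C3 methyl are all equatorial; C4 equilibrates through the nitronate to equatorial nitro and is erased later. The step needs a single Michael addition, which about one equivalent of 4 and the fast intramolecular aldol should secure, and it needs the ketol to keep its water, which a catalytic amidine base at or below 0 °C should secure because E1cB loss of hydroxide is slow there.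

Step 3
Reactants: 6 (1R,2R,4S,5S)-2-acetyl-5-methyl-4-nitrocyclohexan-1-ol; 7 diethylphosphonoacetic acid
Product: 8 (1R,2R,4S,5S)-2-acetyl-5-methyl-4-nitrocyclohexyl 2-(diethoxyphosphoryl)acetate
Conditions: N,N'-dicyclohexylcarbodiimide (DCC), 4-(dimethylamino)pyridine (DMAP, 5 mol %), CH2Cl2, 0 °C to rt
Reagents that add atoms: none
Why: Steglich esterification of the secondary C1 alcohol under nearly neutral conditions, which should leave the β-ketol intact and touches no stereocentre.

Step 4
Reactants: 8 (1R,2R,4S,5S)-2-acetyl-5-methyl-4-nitrocyclohexyl 2-(diethoxyphosphoryl)acetate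
Product: 9 (4aS,6S,7S,8aR)-4,7-dimethyl-6-nitro-4a,5,6,7,8,8a-hexahydro-2H-chromen-2-one
Conditions: LiCl (5 equiv), i-Pr2NEt (3 equiv), MeCN, 0 °C to rt
Reagents that add atoms: none
Why: Intramolecular Horner–Wadsworth–Emmons olefination under Masamune–Roush conditions, in which the lithium-chelated phosphonate is deprotonated by the weak amine and closes onto the C7 ketone (6-exo-trig) to give the C7=C8 alkene inside a trans-fused lactone; C1 is untouched, C6 is already equatorial, and the nitro group is only reversibly deprotonated.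

Step 5
Reactants: 9 (4aS,6S,7S,8aR)-4,7-dimethyl-6-nitro-4a,5,6,7,8,8a-hexahydro-2H-chromen-2-one
Product: 11 (4aS,7S,8aR)-4,7-dimethyl-4a,7,8,8a-tetrahydro-2H-chromene-2,6(5H)-dione, via potassium C4-nitronate 10 (not isolated)
Conditions: KOt-Bu (1.05 equiv), THF, 0 °C; then 2KHSO5·KHSO4·K2SO4 (Oxone), Na2HPO4, H2O–MeOH, 0 °C
Reagents that add atoms: potassium peroxymonosulfate (active salt of Oxone), [K+].[O-]S(=O)(=O)OO
Why: Oxidative Nef reaction, in which the nitronate carbon is oxidised by peroxymonosulfate and nitrite is expelled to give the C4 ketone; the electron-poor lactone alkene should be inert to the buffered oxidant, and C3, now α to a ketone, already sits in its preferred equatorial configuration.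

Step 6
Reactants: 11 (4aS,7S,8aR)-4,7-dimethyl-4a,7,8,8a-tetrahydro-2H-chromene-2,6(5H)-dione
Product: 12 (4aS,6R,7S,8aR)-6-hydroxy-4,7-dimethyl-4a,5,6,7,8,8a-hexahydro-2H-chromen-2-one
Conditions: LiBH(s-Bu)3 (L-Selectride, 1.05 equiv), THF, −78 °C; AcOH quench at −78 °C
Reagents that add atoms: none
Why: Diastereoselective ketone reduction by a bulky trialkylborohydride, which should attack the C4 carbonyl along the equatorial trajectory (the axial one is blocked by the axial hydrogens at C2 and C6) and give the axial (4R) alcohol cis to the C3 methyl, while the β,β-disubstituted unsaturated lactone should not react at −78 °C.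

Step 7
Reactants: 12 (4aS,6R,7S,8aR)-6-hydroxy-4,7-dimethyl-4a,5,6,7,8,8a-hexahydro-2H-chromen-2-one
Product: 13 (4aS,6R,7S,8aR)-4,7-dimethyl-6-[(triethylsilyl)oxy]-4a,5,6,7,8,8a-hexahydro-2H-chromen-2-one
Conditions: Et3SiOTf, 2,6-lutidine, CH2Cl2, −78 °C to 0 °C
Reagents that add atoms: triethylsilyl trifluoromethanesulfonate, CC[Si](CC)(CC)OS(=O)(=O)C(F)(F)F
Why: Silyl ether formation with a silyl triflate, reactive enough for the hindered axial C4 alcohol; the triethylsilyl group is chosen because it can be removed at the end under buffered fluoride.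

Step 8
Reactants: 13 (4aS,6R,7S,8aR)-4,7-dimethyl-6-[(triethylsilyl)oxy]-4a,5,6,7,8,8a-hexahydro-2H-chromen-2-one
Product: 14 (4R,4aS,6R,7S,8aR)-4,7-dimethyl-6-[(triethylsilyl)oxy]octahydro-2H-chromen-2-one
Conditions: Cu(OAc)2·H2O (5 mol %), 1,2-bis(diphenylphosphino)benzene (5 mol %), (EtO)2MeSiH (3 equiv), t-BuOH (2 equiv), toluene, 0 °C to rt
Reagents that add atoms: none
Why: Ligand-accelerated copper hydride conjugate reduction of an unsaturated lactone, in which hydride should reach C7 along the axial trajectory anti to the axial C6–H of the trans-fused half-chair (chair-like enolate), so that H7 ends on the face of H1 and the C7 methyl is equatorial on the lactone ring, which is (7R).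

Step 9
Reactants: 14 (4R,4aS,6R,7S,8aR)-4,7-dimethyl-6-[(triethylsilyl)oxy]octahydro-2H-chromen-2-one; 15 1-bromo-2-methylprop-1-ene
Product: 18 (6R)-6-[(1S,2R,4S,5R)-2-hydroxy-4-methyl-5-(triethylsilyloxy)cyclohexyl]-2-methylhept-2-en-4-one, via 2-methylprop-1-enyllithium 16 (not isolated), via lithium lactolate 17 (not isolated)
Conditions: 15 (1.3 equiv), t-BuLi (2.6 equiv), Et2O, −78 °C; then 14, THF, −78 °C; AcOH quench at −78 °C
Reagents that add atoms: none
Why: Mono-addition of an alkenyllithium (from bromine–lithium exchange) to a δ-lactone, in which the tetrahedral lithium lactolate is stable at −78 °C and opens to the ketone only on protonation, so a second addition should be avoided; the opening frees the C1 hydroxyl, installs C10=C11 and touches no stereocentre.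

Step 10
Reactants: 18 (6R)-6-[(1S,2R,4S,5R)-2-hydroxy-4-methyl-5-(triethylsilyloxy)cyclohexyl]-2-methylhept-2-en-4-one; 19 angelic acid
Product: 21 (1R,2S,4R,5S)-5-methyl-2-[(2R)-6-methyl-4-oxohept-5-en-2-yl]-4-(triethylsilyloxy)cyclohexyl (2Z)-2-methylbut-2-enoate, via angelic 2,4,6-trichlorobenzoic anhydride 20 (not isolated)
Conditions: 19, 2,4,6-trichlorobenzoyl chloride, Et3N, toluene, rt; then 18, 80 °C
Reagents that add atoms: none
Why: Yamaguchi-type mixed-anhydride esterification run without a nucleophilic catalyst, which should acylate the hindered C1 alcohol at the less hindered angeloyl carbonyl while keeping Z to E isomerisation (conjugate addition–elimination) to the tiglate low.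

Step 11
Reactants: 21 (1R,2S,4R,5S)-5-methyl-2-[(2R)-6-methyl-4-oxohept-5-en-2-yl]-4-(triethylsilyloxy)cyclohexyl (2Z)-2-methylbut-2-enoate
Product: 22 (1R,2S,4R,5S)-2-[(2R,4R)-4-hydroxy-6-methylhept-5-en-2-yl]-5-methyl-4-(triethylsilyloxy)cyclohexyl (2Z)-2-methylbut-2-enoate
Conditions: (S)-1-methyl-3,3-diphenyltetrahydro-1H,3H-pyrrolo[1,2-c][1,3,2]oxazaborole [(S)-Me-CBS, 0.3 equiv], catecholborane (1.5 equiv), toluene, −78 °C; then MeOH, aq. NaHCO3
Reagents that add atoms: none
Why: Corey–Bakshi–Shibata reduction, in which the (S)-oxazaborolidine should bind the C9 ketone with the isobutenyl group as the large substituent and deliver hydride in the sense that turns acetophenone into (R)-1-phenylethanol, giving the (9R) allylic alcohol; catecholborane at −78 °C should spare the angelate and both alkenes.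

Step 12
Reactants: 22 (1R,2S,4R,5S)-2-[(2R,4R)-4-hydroxy-6-methylhept-5-en-2-yl]-5-methyl-4-(triethylsilyloxy)cyclohexyl (2Z)-2-methylbut-2-enoate
Product: 23 (1R,2S,4R,5S)-2-[(2R,4R)-4-acetoxy-6-methylhept-5-en-2-yl]-5-methyl-4-(triethylsilyloxy)cyclohexyl (2Z)-2-methylbut-2-enoate
Conditions: Ac2O, pyridine, DMAP (cat.), CH2Cl2, 0 °C to rt
Reagents that add atoms: acetic anhydride, CC(=O)OC(C)=O
Why: DMAP-catalysed acetylation of the secondary allylic alcohol at oxygen, with retention at C9.

Step 13
Reactants: 23 (1R,2S,4R,5S)-2-[(2R,4R)-4-acetoxy-6-methylhept-5-en-2-yl]-5-methyl-4-(triethylsilyloxy)cyclohexyl (2Z)-2-methylbut-2-enoate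
Product: 24 (1R,2S,4R,5S)-2-[(2R,4R)-4-acetoxy-6-methylhept-5-en-2-yl]-4-hydroxy-5-methylcyclohexyl (2Z)-2-methylbut-2-enoate (CNP0237033.1)
Conditions: HF·pyridine, pyridine, THF, 0 °C to rt
Reagents that add atoms: none
Why: Fluoride-mediated cleavage of the triethylsilyl ether, buffered with pyridine so that the allylic acetate should not ionise and the angelate should not isomerise; no stereocentre is touched.

**Compound list**

1 | (E)-crotonaldehyde [(2E)-but-2-enal] | C/C=C/C=O | starting material
2 | nitromethane | C[N+](=O)[O-] | starting material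
3 | (3S)-3-methyl-4-nitrobutanal | O=CC[C@H](C)C[N+](=O)[O-] | intermediate
4 | methyl vinyl ketone (but-3-en-2-one) | CC(=O)C=C | starting material
5 | (3S)-3-methyl-4-nitro-7-oxooctanal (Michael adduct, both C4 epimers) | O=CC[C@H](C)C(CCC(C)=O)[N+](=O)[O-] | intermediate
6 | (1R,2R,4S,5S)-2-acetyl-5-methyl-4-nitrocyclohexan-1-ol (all substituents equatorial) | O[C@@H]1C[C@H](C)[C@@H]([N+](=O)[O-])C[C@H]1C(C)=O | intermediate
7 | diethylphosphonoacetic acid | OC(=O)CP(=O)(OCC)OCC | starting material
8 | (1R,2R,4S,5S)-2-acetyl-5-methyl-4-nitrocyclohexyl 2-(diethoxyphosphoryl)acetate | CCOP(=O)(OCC)CC(=O)O[C@@H]1C[C@H](C)[C@@H]([N+](=O)[O-])C[C@H]1C(C)=O | intermediate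
9 | (4aS,6S,7S,8aR)-4,7-dimethyl-6-nitro-4a,5,6,7,8,8a-hexahydro-2H-chromen-2-one (trans-fused) | O=C1C=C(C)[C@@H]2C[C@H]([N+](=O)[O-])[C@@H](C)C[C@H]2O1 | intermediate
10 | potassium C4-nitronate of 9 | O=C1C=C(C)[C@@H]2CC(=[N+]([O-])[O-])[C@@H](C)C[C@H]2O1.[K+] | intermediate
11 | (4aS,7S,8aR)-4,7-dimethyl-4a,7,8,8a-tetrahydro-2H-chromene-2,6(5H)-dione | O=C1C=C(C)[C@@H]2CC(=O)[C@@H](C)C[C@H]2O1 | intermediate
12 | (4aS,6R,7S,8aR)-6-hydroxy-4,7-dimethyl-4a,5,6,7,8,8a-hexahydro-2H-chromen-2-one (axial C4–OH) | O=C1C=C(C)[C@@H]2C[C@@H](O)[C@@H](C)C[C@H]2O1 | intermediate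
13 | (4aS,6R,7S,8aR)-4,7-dimethyl-6-[(triethylsilyl)oxy]-4a,5,6,7,8,8a-hexahydro-2H-chromen-2-one | O=C1C=C(C)[C@@H]2C[C@@H](O[Si](CC)(CC)CC)[C@@H](C)C[C@H]2O1 | intermediate
14 | (4R,4aS,6R,7S,8aR)-4,7-dimethyl-6-[(triethylsilyl)oxy]octahydro-2H-chromen-2-one | O=C1C[C@@H](C)[C@@H]2C[C@@H](O[Si](CC)(CC)CC)[C@@H](C)C[C@H]2O1 | intermediate
15 | 1-bromo-2-methylprop-1-ene | BrC=C(C)C | starting material
16 | 2-methylprop-1-enyllithium | [Li]C=C(C)C | intermediate
17 | lithium (4R,4aS,6R,7S,8aR)-4,7-dimethyl-2-(2-methylprop-1-en-1-yl)-6-[(triethylsilyl)oxy]octahydro-2H-chromen-2-olate (lactolate, both C9 epimers) | [Li]OC1(C=C(C)C)C[C@@H](C)[C@@H]2C[C@@H](O[Si](CC)(CC)CC)[C@@H](C)C[C@H]2O1 | intermediate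
18 | (6R)-6-[(1S,2R,4S,5R)-2-hydroxy-4-methyl-5-(triethylsilyloxy)cyclohexyl]-2-methylhept-2-en-4-one | O[C@@H]1C[C@H](C)[C@H](O[Si](CC)(CC)CC)C[C@H]1[C@H](C)CC(=O)C=C(C)C | intermediate
19 | angelic acid [(2Z)-2-methylbut-2-enoic acid] | C/C=C(/C)C(=O)O | starting material
20 | (2Z)-2-methylbut-2-enoic 2,4,6-trichlorobenzoic anhydride | C/C=C(/C)C(=O)OC(=O)c1c(Cl)cc(Cl)cc1Cl | intermediate
21 | (1R,2S,4R,5S)-5-methyl-2-[(2R)-6-methyl-4-oxohept-5-en-2-yl]-4-(triethylsilyloxy)cyclohexyl (2Z)-2-methylbut-2-enoate | C/C=C(/C)C(=O)O[C@@H]1C[C@H](C)[C@H](O[Si](CC)(CC)CC)C[C@H]1[C@H](C)CC(=O)C=C(C)C | intermediate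
22 | (1R,2S,4R,5S)-2-[(2R,4R)-4-hydroxy-6-methylhept-5-en-2-yl]-5-methyl-4-(triethylsilyloxy)cyclohexyl (2Z)-2-methylbut-2-enoate | C/C=C(/C)C(=O)O[C@@H]1C[C@H](C)[C@H](O[Si](CC)(CC)CC)C[C@H]1[C@H](C)C[C@H](C=C(C)C)O | intermediate
23 | (1R,2S,4R,5S)-2-[(2R,4R)-4-acetoxy-6-methylhept-5-en-2-yl]-5-methyl-4-(triethylsilyloxy)cyclohexyl (2Z)-2-methylbut-2-enoate | C/C=C(/C)C(=O)O[C@@H]1C[C@H](C)[C@H](O[Si](CC)(CC)CC)C[C@H]1[C@H](C)C[C@H](C=C(C)C)OC(C)=O | intermediate
24 | (1R,2S,4R,5S)-2-[(2R,4R)-4-acetoxy-6-methylhept-5-en-2-yl]-4-hydroxy-5-methylcyclohexyl (2Z)-2-methylbut-2-enoate | C/C=C(/C)C(=O)O[C@@H]1C[C@H](C)[C@H](O)C[C@H]1[C@H](C)C[C@H](C=C(C)C)OC(C)=O | target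

**Count**

Total steps: 13. Longest linear sequence: 13 steps (1 and 2 to 24).

**Steps most likely to fail**

1. Step 2. The nitronate may be alkylated by a second molecule of 4, the free aldehyde may condense intermolecularly, the ketol may lose water, or equilibration may stop short and leave C1/C6 epimers. The fallback sets out from 3 and comes back at 6. It separates the two bond formations and keeps the aldehyde masked during the Michael addition. Compound 3 is converted with HC(OMe)3 and pyridinium p-toluenesulfonate in MeOH into the dimethyl acetal (3S)-1,1-dimethoxy-3-methyl-4-nitrobutane F1. DBU-catalysed Michael addition of F1 to 4 in MeCN then gives (6S)-8,8-dimethoxy-6-methyl-5-nitrooctan-2-one F2. Mild acid hydrolysis (Amberlyst-15, wet acetone) releases keto aldehyde 5, which is isolated. It is cyclised in a separate flask by classical ketol formation (catalytic K2CO3, MeOH, 0 °C); the all-equatorial isomer 6 is collected and the remainder is re-equilibrated.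

2. Step 8. Hydride may be delivered to the wrong face of C7, or the hindered β,β-disubstituted enoate may not be reduced at all. The fallback sets out from 13 and comes back at 14, and replaces substrate control by catalyst control on an open-chain alkene. Reduction of 13 with i-Bu2AlH (CH2Cl2, −78 °C to 0 °C) opens the lactone to the allylic diol (1R,2S,4R,5S)-2-[(2Z)-4-hydroxybut-2-en-2-yl]-5-methyl-4-[(triethylsilyl)oxy]cyclohexan-1-ol F3. Hydrogenation of the allylic alcohol with Ru(OAc)2[(S)-BINAP] and H2 in MeOH follows; the sense known for Z-configured γ,γ-disubstituted allylic alcohols corresponds to 7R here. It should give (1R,2S,4R,5S)-2-[(2R)-4-hydroxybutan-2-yl]-5-methyl-4-[(triethylsilyl)oxy]cyclohexan-1-ol F4. Oxidative lactonisation with PhI(OAc)2 and catalytic 2,2,6,6-tetramethylpiperidin-1-oxyl (TEMPO) in CH2Cl2 oxidises the primary C9 alcohol and then the lactol, and returns 14.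

3. Step 11. The oxazaborolidine complex may discriminate poorly between the isobutenyl side and the branched alkyl side of the C9 ketone, giving low selectivity at C9. The fallback sets out from 21 and comes back at 23, and replaces reagent-controlled reduction by a stereoconvergent acetylation. Luche reduction of 21 (NaBH4, CeCl3·7H2O, MeOH, −78 °C) gives both C9 epimers: 22 and (1R,2S,4R,5S)-2-[(2R,4S)-4-hydroxy-6-methylhept-5-en-2-yl]-5-methyl-4-(triethylsilyloxy)cyclohexyl (2Z)-2-methylbut-2-enoate F5. They are separated by chromatography. Compound 22 is acetylated as in step 12. F5 is converted into the same acetate 23 by Mitsunobu esterification with acetic acid (PPh3, diisopropyl azodicarboxylate, toluene, 0 °C), which inverts C9.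

**Further compounds**

F1 | step 2 | (3S)-1,1-dimethoxy-3-methyl-4-nitrobutane | COC(OC)C[C@H](C)C[N+](=O)[O-]
F2 | step 2 | (6S)-8,8-dimethoxy-6-methyl-5-nitrooctan-2-one (both C5 epimers) | COC(OC)C[C@H](C)C(CCC(C)=O)[N+](=O)[O-]
F3 | step 8 | (1R,2S,4R,5S)-2-[(2Z)-4-hydroxybut-2-en-2-yl]-5-methyl-4-[(triethylsilyl)oxy]cyclohexan-1-ol | O[C@@H]1C[C@H](C)[C@H](O[Si](CC)(CC)CC)C[C@H]1/C(C)=C\CO
F4 | step 8 | (1R,2S,4R,5S)-2-[(2R)-4-hydroxybutan-2-yl]-5-methyl-4-[(triethylsilyl)oxy]cyclohexan-1-ol | O[C@@H]1C[C@H](C)[C@H](O[Si](CC)(CC)CC)C[C@H]1[C@H](C)CCO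
F5 | step 11 | (1R,2S,4R,5S)-2-[(2R,4S)-4-hydroxy-6-methylhept-5-en-2-yl]-5-methyl-4-(triethylsilyloxy)cyclohexyl (2Z)-2-methylbut-2-enoate | C/C=C(/C)C(=O)O[C@@H]1C[C@H](C)[C@H](O[Si](CC)(CC)CC)C[C@H]1[C@H](C)C[C@@H](C=C(C)C)O
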